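**Plan**

- Retrosynthesis (chroman numbering O1, C2–C4, C4a, C5–C8, C8a; ring A is the acylated chroman benzene ring, ring B the 4-hydroxy-3-prenylphenyl ring): remove the silyl group from the ring B oxygen, trace the C3–C4 single bond back to a 2H-chromene alkene, open the pyran at C4a–C4 (alkyne hydroarylation) and then at O1–C2 (propargylic ether), cut the aryl–carbonyl bond C6–C(=O), and cut the ring B aryl–prenyl bond.
- Enabling feature: O1 on C8a is para to the acyl-bearing C6. Before the pyran closes, the 2,6-dihydroxy-4-alkoxy acyl ring is therefore symmetric about the C6–C8a axis, and the two carbons flanking that oxygen (future C4a and C8) are equivalent. A tether on that oxygen can only give the 6-acyl-5,7-dihydroxychromene.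
- Forward order: ring B is prenylated, silylated and turned into a Weinreb amide; lithiated tris-MOM phloroglucinol is acylated with it (chain joined); MOM removal and etherification of the para hydroxyl follow; the gold-catalysed 6-endo closure builds the pyran, the only ring made; C3=C4 is hydrogenated and the silyl ether cleaved.
- Stereochemistry: the target has no stereocentre and no stereogenic double bond, so nothing has to be set; the route needs only site- and chemoselectivity.

Key step: step 8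

Assumption: 3-chloro-3-methylbut-1-yne is a catalogue reagent and is used as purchased.

**Route**

Step 1
Reactants: 1 methyl 3-(4-hydroxyphenyl)propanoate; 2 1-bromo-3-methylbut-2-ene (prenyl bromide)
Product: 3 methyl 3-[4-hydroxy-3-(3-methylbut-2-en-1-yl)phenyl]propanoate
Conditions: NaH (1.0 equiv), toluene, 0 °C to rt; then 2, rt
Reagents that add atoms: none
Why: Ortho C-alkylation of an ambident phenoxide: the tightly ion-paired sodium salt of 1 in a non-polar solvent should be allylated by the primary allylic bromide at a carbon next to oxygen (the para position is blocked and both ortho positions are equivalent), the direct classical entry to ortho-prenylphenols, with the O-prenyl ether as a separable by-product.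

Step 2
Reactants: 3 methyl 3-[4-hydroxy-3-(3-methylbut-2-en-1-yl)phenyl]propanoate
Product: 4 methyl 3-[3-(3-methylbut-2-en-1-yl)-4-(triisopropylsilyloxy)phenyl]propanoate
Conditions: TIPSCl, imidazole, DMF, rt
Reagents that add atoms: chlorotri(propan-2-yl)silane (TIPSCl), CC(C)[Si](Cl)(C(C)C)C(C)C
Why: Imidazole-promoted silylation of a phenol; the triisopropylsilyl ether is chosen because on an aryl oxygen it should withstand the Grignard base, the aryllithium, methanolic HCl and DBU of the following steps and still be cleaved by fluoride at the end.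

Step 3
Reactants: 4 methyl 3-[3-(3-methylbut-2-en-1-yl)-4-(triisopropylsilyloxy)phenyl]propanoate
Product: 5 N-methoxy-N-methyl-3-[3-(3-methylbut-2-en-1-yl)-4-(triisopropylsilyloxy)phenyl]propanamide
Conditions: MeNH(OMe)·HCl, iPrMgCl, THF, −20 to 0 °C
Reagents that add atoms: N,O-dimethylhydroxylamine hydrochloride, CNOC.Cl
Why: Direct aminolysis of the methyl ester by the chloromagnesium amide generated from MeNH(OMe)·HCl and iPrMgCl (Weinreb amide formation), which is fast below 0 °C and leaves the silyl ether and the alkene alone.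

Step 4
Reactants: 6 phloroglucinol (benzene-1,3,5-triol)
Product: 7 1,3,5-tris(methoxymethoxy)benzene
Conditions: NaH, MOMCl, DMF, 0 °C to rt
Reagents that add atoms: chloromethyl methyl ether (MOMCl), COCCl
Why: Threefold Williamson-type etherification (MOM protection) of the phenoxide oxygens gives a threefold-symmetric arene in which every ring hydrogen lies between two coordinating acetal ethers.

Step 5
Reactants: 7 1,3,5-tris(methoxymethoxy)benzene; 5 N-methoxy-N-methyl-3-[3-(3-methylbut-2-en-1-yl)-4-(triisopropylsilyloxy)phenyl]propanamide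
Product: 10 3-[3-(3-methylbut-2-en-1-yl)-4-(triisopropylsilyloxy)phenyl]-1-[2,4,6-tris(methoxymethoxy)phenyl]propan-1-one, via [2,4,6-tris(methoxymethoxy)phenyl]lithium 8 (not isolated), via lithium hemiaminal alkoxide 9 (not isolated)
Conditions: n-BuLi, THF, 0 °C; then 5, −78 to 0 °C; aq. NH4Cl
Reagents that add atoms: none
Why: Directed ortho-metalation followed by Weinreb ketone synthesis: n-BuLi removes one of the three equivalent ring hydrogens of 7, each flanked by two MOM ethers, and the five-membered N-methoxy chelate 9 formed on addition to 5 holds the tetrahedral stage until aqueous work-up, so no tertiary alcohol should form.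

Step 6
Reactants: 10 3-[3-(3-methylbut-2-en-1-yl)-4-(triisopropylsilyloxy)phenyl]-1-[2,4,6-tris(methoxymethoxy)phenyl]propan-1-one
Product: 11 3-[3-(3-methylbut-2-en-1-yl)-4-(triisopropylsilyloxy)phenyl]-1-(2,4,6-trihydroxyphenyl)propan-1-one
Conditions: HCl (1.25 M in MeOH), THF, 40 °C
Reagents that add atoms: none
Why: Acid-catalysed acetal exchange with methanol (MOM cleavage) frees the three phenols as dimethoxymethane, while the acid-robust aryl triisopropylsilyl ether and the prenyl alkene, which has no free neighbouring hydroxyl to cyclise onto, should survive the mild conditions.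

Step 7
Reactants: 11 3-[3-(3-methylbut-2-en-1-yl)-4-(triisopropylsilyloxy)phenyl]-1-(2,4,6-trihydroxyphenyl)propan-1-one; 12 3-chloro-3-methylbut-1-yne
Product: 13 1-[2,6-dihydroxy-4-(2-methylbut-3-yn-2-yloxy)phenyl]-3-[3-(3-methylbut-2-en-1-yl)-4-(triisopropylsilyloxy)phenyl]propan-1-one
Conditions: CuCl2·2H2O (1 mol%), DBU (1.2 equiv), MeCN, −5 to 0 °C
Reagents that add atoms: none
Why: Copper-catalysed propargylic substitution (etherification of a phenol by a tertiary propargylic chloride through a copper acetylide and its allenylidene-type cation): with about one equivalent of DBU only the hydroxyl para to the carbonyl is ionised, since it is the most acidic and the only one not locked in a hydrogen bond to the ketone, so the ether should form there.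

Step 8
Reactants: 13 1-[2,6-dihydroxy-4-(2-methylbut-3-yn-2-yloxy)phenyl]-3-[3-(3-methylbut-2-en-1-yl)-4-(triisopropylsilyloxy)phenyl]propan-1-one
Product: 14 1-(5,7-dihydroxy-2,2-dimethyl-2H-chromen-6-yl)-3-[3-(3-methylbut-2-en-1-yl)-4-(triisopropylsilyloxy)phenyl]propan-1-one
Conditions: Ph3PAuNTf2 (3 mol%), CH2Cl2, rt
Reagents that add atoms: none
Why: Cationic monovalent gold binds the terminal alkyne of 13, the ring carbon ortho to the ether oxygen attacks the alkyne terminus in a Friedel–Crafts-type step, and rearomatisation followed by protodeauration releases the 2H-chromene. The closest known reaction is the gold- or platinum-catalysed intramolecular hydroarylation of aryl 1,1-dimethylpropargyl ethers to 2,2-dimethyl-2H-chromenes. The pyran ring closes in the 6-endo-dig mode by forming C4a–C4, helped by the gem-dimethyl group, which favours the folded conformer. No stereocentre is created. The step needs site selectivity on ring A, endo over 5-exo closure and preference for the alkyne over the prenyl alkene. The two carbons flanking the ether oxygen are equivalent by the symmetry of the 2,6-dihydroxy-4-alkoxyacyl ring so either attack gives the 6-acyl-5,7-dihydroxychromene, a terminal alkyne facing a ring carbon activated by three oxygens closes endo, and the carbophilic gold cation prefers alkynes to an isolated trisubstituted alkene whose neighbouring phenol oxygen is silylated.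

Step 9
Reactants: 14 1-(5,7-dihydroxy-2,2-dimethyl-2H-chromen-6-yl)-3-[3-(3-methylbut-2-en-1-yl)-4-(triisopropylsilyloxy)phenyl]propan-1-one
Product: 15 1-(5,7-dihydroxy-2,2-dimethyl-3,4-dihydro-2H-chromen-6-yl)-3-[3-(3-methylbut-2-en-1-yl)-4-(triisopropylsilyloxy)phenyl]propan-1-one
Conditions: H2 (1 atm), RhCl(PPh3)3 (5 mol%), toluene–EtOH 1:1, rt
Reagents that add atoms: none
Why: Homogeneous rhodium-catalysed hydrogenation (Wilkinson-type), whose rate falls steeply with alkene substitution, so that the cis-disubstituted C3=C4 bond of the chromene should be saturated before the trisubstituted prenyl alkene when the uptake is stopped at one equivalent of H2, the ketone, phenols and silyl ether being inert.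

Step 10
Reactants: 15 1-(5,7-dihydroxy-2,2-dimethyl-3,4-dihydro-2H-chromen-6-yl)-3-[3-(3-methylbut-2-en-1-yl)-4-(triisopropylsilyloxy)phenyl]propan-1-one
Product: 16 1-(5,7-dihydroxy-2,2-dimethyl-3,4-dihydro-2H-chromen-6-yl)-3-[4-hydroxy-3-(3-methylbut-2-en-1-yl)phenyl]propan-1-one (target)
Conditions: TBAF, AcOH, THF, 0 °C
Reagents that add atoms: none
Why: Fluoride-induced cleavage of the aryl silyl ether (formation of the strong Si–F bond), buffered with acetic acid so that the acidic acylphloroglucinol hydroxyls and the ketone are not exposed to strongly basic fluoride, should release the target.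

**Compound list**

1 | methyl 3-(4-hydroxyphenyl)propanoate | COC(=O)CCc1ccc(O)cc1 | starting material
2 | 1-bromo-3-methylbut-2-ene (prenyl bromide) | CC(C)=CCBr | starting material
3 | methyl 3-[4-hydroxy-3-(3-methylbut-2-en-1-yl)phenyl]propanoate | COC(=O)CCc1ccc(O)c(CC=C(C)C)c1 | intermediate
4 | methyl 3-[3-(3-methylbut-2-en-1-yl)-4-(triisopropylsilyloxy)phenyl]propanoate | COC(=O)CCc1ccc(O[Si](C(C)C)(C(C)C)C(C)C)c(CC=C(C)C)c1 | intermediate
5 | N-methoxy-N-methyl-3-[3-(3-methylbut-2-en-1-yl)-4-(triisopropylsilyloxy)phenyl]propanamide | CON(C)C(=O)CCc1ccc(O[Si](C(C)C)(C(C)C)C(C)C)c(CC=C(C)C)c1 | intermediate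
6 | phloroglucinol (benzene-1,3,5-triol) | Oc1cc(O)cc(O)c1 | starting material
7 | 1,3,5-tris(methoxymethoxy)benzene | COCOc1cc(OCOC)cc(OCOC)c1 | intermediate
8 | [2,4,6-tris(methoxymethoxy)phenyl]lithium | [Li]c1c(OCOC)cc(OCOC)cc1OCOC | intermediate
9 | lithium 1-[methoxy(methyl)amino]-3-[3-(3-methylbut-2-en-1-yl)-4-(triisopropylsilyloxy)phenyl]-1-[2,4,6-tris(methoxymethoxy)phenyl]propan-1-olate (racemic hemiaminal alkoxide) | CON(C)C(O[Li])(CCc1ccc(O[Si](C(C)C)(C(C)C)C(C)C)c(CC=C(C)C)c1)c1c(OCOC)cc(OCOC)cc1OCOC | intermediate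
10 | 3-[3-(3-methylbut-2-en-1-yl)-4-(triisopropylsilyloxy)phenyl]-1-[2,4,6-tris(methoxymethoxy)phenyl]propan-1-one | COCOc1cc(OCOC)c(C(=O)CCc2ccc(O[Si](C(C)C)(C(C)C)C(C)C)c(CC=C(C)C)c2)c(OCOC)c1 | intermediate
11 | 3-[3-(3-methylbut-2-en-1-yl)-4-(triisopropylsilyloxy)phenyl]-1-(2,4,6-trihydroxyphenyl)propan-1-one | CC(C)=CCc1cc(CCC(=O)c2c(O)cc(O)cc2O)ccc1O[Si](C(C)C)(C(C)C)C(C)C | intermediate
12 | 3-chloro-3-methylbut-1-yne | CC(C)(Cl)C#C | starting material
13 | 1-[2,6-dihydroxy-4-(2-methylbut-3-yn-2-yloxy)phenyl]-3-[3-(3-methylbut-2-en-1-yl)-4-(triisopropylsilyloxy)phenyl]propan-1-one | CC(C)=CCc1cc(CCC(=O)c2c(O)cc(OC(C)(C)C#C)cc2O)ccc1O[Si](C(C)C)(C(C)C)C(C)C | intermediate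
14 | 1-(5,7-dihydroxy-2,2-dimethyl-2H-chromen-6-yl)-3-[3-(3-methylbut-2-en-1-yl)-4-(triisopropylsilyloxy)phenyl]propan-1-one | CC(C)=CCc1cc(CCC(=O)c2c(O)cc3c(c2O)C=CC(C)(C)O3)ccc1O[Si](C(C)C)(C(C)C)C(C)C | intermediate
15 | 1-(5,7-dihydroxy-2,2-dimethyl-3,4-dihydro-2H-chromen-6-yl)-3-[3-(3-methylbut-2-en-1-yl)-4-(triisopropylsilyloxy)phenyl]propan-1-one | CC(C)=CCc1cc(CCC(=O)c2c(O)cc3c(c2O)CCC(C)(C)O3)ccc1O[Si](C(C)C)(C(C)C)C(C)C | intermediate
16 | 1-(5,7-dihydroxy-2,2-dimethyl-3,4-dihydro-2H-chromen-6-yl)-3-[4-hydroxy-3-(3-methylbut-2-en-1-yl)phenyl]propan-1-one | CC(C)=CCc1cc(CCC(=O)c2c(O)cc3c(c2O)CCC(C)(C)O3)ccc1O | target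

**Step count and risks**

Total step count: 10. Longest linear sequence: 9 steps (1 → 3 → 4 → 5 → 10 → 11 → 13 → 14 → 15 → 16; step 4 lies on the ring A branch).

Steps most likely to fail:

Step 7. Site control in the etherification may be lost: alkylation could spread to a chelated ortho hydroxyl, a second alkylation could follow, or the electron-rich ring could be C-alkylated. The fallback fixes the para oxygen by protecting-group differentiation, so that only one hydroxyl is free when the ether is made. It sets out from 6 and uses 5. Statistical protection of 6 (MOMCl 2 equiv, iPr2NEt, DMF) should give 3,5-bis(methoxymethoxy)phenol F1, and silylation (TIPSCl, imidazole) [3,5-bis(methoxymethoxy)phenoxy]triisopropylsilane F2. n-BuLi should remove the hydrogen between the two MOM ethers, since the bulky silyl ether does not direct, to give [2,6-bis(methoxymethoxy)-4-(triisopropylsilyloxy)phenyl]lithium F3. Addition to 5 leads through the lithium hemiaminal alkoxide lithium 1-[2,6-bis(methoxymethoxy)-4-(triisopropylsilyloxy)phenyl]-1-[methoxy(methyl)amino]-3-[3-(3-methylbut-2-en-1-yl)-4-(triisopropylsilyloxy)phenyl]propan-1-olate F4 to the ketone 1-[2,6-bis(methoxymethoxy)-4-(triisopropylsilyloxy)phenyl]-3-[3-(3-methylbut-2-en-1-yl)-4-(triisopropylsilyloxy)phenyl]propan-1-one F5. K2CO3 in MeOH at 0 °C should cleave only the silyl ether para to the ketone, whose phenoxide is by far the better leaving group and which is unhindered, giving 1-[4-hydroxy-2,6-bis(methoxymethoxy)phenyl]-3-[3-(3-methylbut-2-en-1-yl)-4-(triisopropylsilyloxy)phenyl]propan-1-one F6. The copper-catalysed etherification with 12 then has a single hydroxyl to react with and should give 1-[2,6-bis(methoxymethoxy)-4-(2-methylbut-3-yn-2-yloxy)phenyl]-3-[3-(3-methylbut-2-en-1-yl)-4-(triisopropylsilyloxy)phenyl]propan-1-one F7. Mild methanolic HCl removes the two MOM groups next to the carbonyl and the route is rejoined at 13.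

Step 9. Over-reduction is the danger: the prenyl alkene may be saturated at a rate too close to that of the chromene alkene, which is hindered by the neighbouring quaternary carbon. The fallback brings the prenyl group in only after the hydrogenation. It sets out from 1. Ortho-bromination (NBS, MeCN) should give methyl 3-(3-bromo-4-hydroxyphenyl)propanoate F8. The operations of steps 2 and 3 then give methyl 3-[3-bromo-4-(triisopropylsilyloxy)phenyl]propanoate F9 and 3-[3-bromo-4-(triisopropylsilyloxy)phenyl]-N-methoxy-N-methylpropanamide F10. Addition of 8 (made from 7 as in step 5) leads through lithium 3-[3-bromo-4-(triisopropylsilyloxy)phenyl]-1-[methoxy(methyl)amino]-1-[2,4,6-tris(methoxymethoxy)phenyl]propan-1-olate F11 to 3-[3-bromo-4-(triisopropylsilyloxy)phenyl]-1-[2,4,6-tris(methoxymethoxy)phenyl]propan-1-one F12. The conditions of steps 6, 7 and 8 should give in turn 3-[3-bromo-4-(triisopropylsilyloxy)phenyl]-1-(2,4,6-trihydroxyphenyl)propan-1-one F13, 3-[3-bromo-4-(triisopropylsilyloxy)phenyl]-1-[2,6-dihydroxy-4-(2-methylbut-3-yn-2-yloxy)phenyl]propan-1-one F14 and 3-[3-bromo-4-(triisopropylsilyloxy)phenyl]-1-(5,7-dihydroxy-2,2-dimethyl-2H-chromen-6-yl)propan-1-one F15. With no other alkene present, hydrogenation over RhCl(PPh3)3, which leaves the aryl bromide alone, can be driven to completion to give 3-[3-bromo-4-(triisopropylsilyloxy)phenyl]-1-(5,7-dihydroxy-2,2-dimethyl-3,4-dihydro-2H-chromen-6-yl)propan-1-one F16. Stille coupling with tributyl(3-methylbut-2-en-1-yl)stannane (zerovalent palladium, Pd(PPh3)4, DMF, 90 °C) then installs the prenyl group and the route is rejoined at 15.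

Step 8. The cyclisation may stall because the chelating dihydroxy ketone deactivates the gold catalyst, or adventitious acid may strip the tertiary propargyl group. The fallback leaves metal catalysis for a purely thermal pericyclic cascade that forms the same C4a–C4 bond and the same pyran. It sets out from 13, heated in N,N-diethylaniline at about 180 °C. Aromatic propargyl Claisen [3,3] shift and enolisation should give 3-[3-(3-methylbut-2-en-1-yl)-4-(triisopropylsilyloxy)phenyl]-1-[2,4,6-trihydroxy-3-(3-methylbuta-1,2-dien-1-yl)phenyl]propan-1-one F17. A [1,5]-hydrogen shift gives the ortho-quinone methide (6Z)-3,5-dihydroxy-6-(3-methylbut-2-en-1-ylidene)-4-{3-[3-(3-methylbut-2-en-1-yl)-4-(triisopropylsilyloxy)phenyl]propanoyl}cyclohexa-2,4-dien-1-one F18. Oxa-6π electrocyclisation closes the ring and the route is rejoined at 14; the ring symmetry again makes the two possible sites of the sigmatropic shift equivalent.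

**Further compounds**

F1 | step 7 | 3,5-bis(methoxymethoxy)phenol | COCOc1cc(O)cc(OCOC)c1
F2 | step 7 | [3,5-bis(methoxymethoxy)phenoxy]triisopropylsilane | COCOc1cc(OCOC)cc(O[Si](C(C)C)(C(C)C)C(C)C)c1
F3 | step 7 | [2,6-bis(methoxymethoxy)-4-(triisopropylsilyloxy)phenyl]lithium | [Li]c1c(OCOC)cc(O[Si](C(C)C)(C(C)C)C(C)C)cc1OCOC
F4 | step 7 | lithium 1-[2,6-bis(methoxymethoxy)-4-(triisopropylsilyloxy)phenyl]-1-[methoxy(methyl)amino]-3-[3-(3-methylbut-2-en-1-yl)-4-(triisopropylsilyloxy)phenyl]propan-1-olate | CON(C)C(O[Li])(CCc1ccc(O[Si](C(C)C)(C(C)C)C(C)C)c(CC=C(C)C)c1)c1c(OCOC)cc(O[Si](C(C)C)(C(C)C)C(C)C)cc1OCOC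
F5 | step 7 | 1-[2,6-bis(methoxymethoxy)-4-(triisopropylsilyloxy)phenyl]-3-[3-(3-methylbut-2-en-1-yl)-4-(triisopropylsilyloxy)phenyl]propan-1-one | CC(C)=CCc1cc(CCC(=O)c2c(OCOC)cc(O[Si](C(C)C)(C(C)C)C(C)C)cc2OCOC)ccc1O[Si](C(C)C)(C(C)C)C(C)C
F6 | step 7 | 1-[4-hydroxy-2,6-bis(methoxymethoxy)phenyl]-3-[3-(3-methylbut-2-en-1-yl)-4-(triisopropylsilyloxy)phenyl]propan-1-one | CC(C)=CCc1cc(CCC(=O)c2c(OCOC)cc(O)cc2OCOC)ccc1O[Si](C(C)C)(C(C)C)C(C)C
F7 | step 7 | 1-[2,6-bis(methoxymethoxy)-4-(2-methylbut-3-yn-2-yloxy)phenyl]-3-[3-(3-methylbut-2-en-1-yl)-4-(triisopropylsilyloxy)phenyl]propan-1-one | CC(C)=CCc1cc(CCC(=O)c2c(OCOC)cc(OC(C)(C)C#C)cc2OCOC)ccc1O[Si](C(C)C)(C(C)C)C(C)C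
F8 | step 9 | methyl 3-(3-bromo-4-hydroxyphenyl)propanoate | COC(=O)CCc1ccc(O)c(Br)c1
F9 | step 9 | methyl 3-[3-bromo-4-(triisopropylsilyloxy)phenyl]propanoate | COC(=O)CCc1ccc(O[Si](C(C)C)(C(C)C)C(C)C)c(Br)c1
F10 | step 9 | 3-[3-bromo-4-(triisopropylsilyloxy)phenyl]-N-methoxy-N-methylpropanamide | CON(C)C(=O)CCc1ccc(O[Si](C(C)C)(C(C)C)C(C)C)c(Br)c1
F11 | step 9 | lithium 3-[3-bromo-4-(triisopropylsilyloxy)phenyl]-1-[methoxy(methyl)amino]-1-[2,4,6-tris(methoxymethoxy)phenyl]propan-1-olate | CON(C)C(O[Li])(CCc1ccc(O[Si](C(C)C)(C(C)C)C(C)C)c(Br)c1)c1c(OCOC)cc(OCOC)cc1OCOC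
F12 | step 9 | 3-[3-bromo-4-(triisopropylsilyloxy)phenyl]-1-[2,4,6-tris(methoxymethoxy)phenyl]propan-1-one | COCOc1cc(OCOC)c(C(=O)CCc2ccc(O[Si](C(C)C)(C(C)C)C(C)C)c(Br)c2)c(OCOC)c1
F13 | step 9 | 3-[3-bromo-4-(triisopropylsilyloxy)phenyl]-1-(2,4,6-trihydroxyphenyl)propan-1-one | O=C(CCc1ccc(O[Si](C(C)C)(C(C)C)C(C)C)c(Br)c1)c1c(O)cc(O)cc1O
F14 | step 9 | 3-[3-bromo-4-(triisopropylsilyloxy)phenyl]-1-[2,6-dihydroxy-4-(2-methylbut-3-yn-2-yloxy)phenyl]propan-1-one | C#CC(C)(C)Oc1cc(O)c(C(=O)CCc2ccc(O[Si](C(C)C)(C(C)C)C(C)C)c(Br)c2)c(O)c1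
F15 | step 9 | 3-[3-bromo-4-(triisopropylsilyloxy)phenyl]-1-(5,7-dihydroxy-2,2-dimethyl-2H-chromen-6-yl)propan-1-one | CC1(C)C=Cc2c(O1)cc(O)c(C(=O)CCc3ccc(O[Si](C(C)C)(C(C)C)C(C)C)c(Br)c3)c2O
F16 | step 9 | 3-[3-bromo-4-(triisopropylsilyloxy)phenyl]-1-(5,7-dihydroxy-2,2-dimethyl-3,4-dihydro-2H-chromen-6-yl)propan-1-one | CC1(C)CCc2c(O1)cc(O)c(C(=O)CCc3ccc(O[Si](C(C)C)(C(C)C)C(C)C)c(Br)c3)c2O
F17 | step 8 | 3-[3-(3-methylbut-2-en-1-yl)-4-(triisopropylsilyloxy)phenyl]-1-[2,4,6-trihydroxy-3-(3-methylbuta-1,2-dien-1-yl)phenyl]propan-1-one | CC(C)=C=Cc1c(O)cc(O)c(C(=O)CCc2ccc(O[Si](C(C)C)(C(C)C)C(C)C)c(CC=C(C)C)c2)c1O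
F18 | step 8 | (6Z)-3,5-dihydroxy-6-(3-methylbut-2-en-1-ylidene)-4-{3-[3-(3-methylbut-2-en-1-yl)-4-(triisopropylsilyloxy)phenyl]propanoyl}cyclohexa-2,4-dien-1-one | CC(C)=C/C=C1\C(=O)C=C(O)C(C(=O)CCc2ccc(O[Si](C(C)C)(C(C)C)C(C)C)c(CC=C(C)C)c2)=C1O
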